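Subtract the impurity from the enzyme before reading any curve. Here is what stands on the bench:

| flask | starting material | second substrate | enzyme | impurity | remark | time |
|---|---|---|---|---|---|---|
| Thursday's | 0.024 M | 0.50 equiv | 0.011 mol% | 2.5 µM | run made earlier |  |
| Saturday's | 0.024 M | 0.50 equiv | 0.011 mol% | 4 µM | run made earlier |  |
| Monday's | 0.024 M | 0.50 equiv | 0.0055 mol% | 1.8 µM | run made earlier |  |
| flask | 0.024 M | 0.500 equiv | 0.011 mol% | 1.8 µM |  | 40 min |

- Thursday's (time / min: target / %, starting material / %): 2.50: 65.5, 34.9; 4.00: 75.3, 23.7; 8.00: 91.5, 8.8; 12.0: 95.6, 5.0; 20.0: 95.2, 5.0; 30.0: 94.7, 5.0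
- Saturday's (time / min: target / %, starting material / %): 2.50: 26.4, 74.1; 4.00: 26.0, 73.8; 8.00: 25.6, 73.9; 12.0: 25.5, 74.1; 20.0: 25.5, 74.0; 30.0: 25.9, 74.3
- Monday's (time / min: target / %, starting material / %): 6.00: 30.4, 69.5; 12.0: 30.2, 69.6; 20.0: 30.4, 68.9; 25.0: 30.5, 69.8; 30.0: 30.7, 69.5

(standard deviation of a reading: 0.3 percentage points)

- steps that have been proposed: second substrate + enzyme <-> complex B; complex B -> enzyme + second product; enzyme + impurity -> spent catalyst; complex A <-> enzyme + target; starting material + enzyme <-> complex A
- the reaction counts as stopped when no species that holds the starting material changes by six tenths of a point or more over the second half of the time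

- at 40 min, what has stopped the reaction, if anything has (no working catalyst is left / all of the starting material has reacted / it is still moving / forward and back rates have come level)
- how much target there is at 40 min, in percent of the starting material charged

The runs read as a ledger in which each impurity takes one enzyme for good. In the flask, 2.64 µM of enzyme is charged and 1.8 µM of impurity is debited, leaving 0.840 µM. That balance is the surviving enzyme, enzyme charged minus impurity charged.

Saturday's run is overdrawn by 1.36 µM and lies flat from its first reading, with target at 25.9% and starting material at 74.3%. Monday's run is overdrawn by 0.480 µM and lies flat with target at 30.7%. Thursday's run keeps a balance of 0.140 µM and runs on, levelling by 12.0 min with target at 95.6% and starting material at 5.0%.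

In the flask the impurity is the limiting reagent of the killing step, since 1.8 µM is less than 2.64 µM. The surviving enzyme is 6.00 times Thursday's, so the starting material should pass into target until the two level, close to Thursday's last entries of 94.7% and 5.0%.

The forecast gives forward and back rates have come level, with 95% of target. Its ground is “Because living catalyst remained, that plateau looks like equilibrium”.

The flask gives 95.1% of target at 40 min: forward and back rates have come level.

    second substrate + enzyme ⇌ complex B (K = 950 /M, k = 2.76 × 10⁶ /M/s)
    complex B → enzyme + second product (k = 268 /s)
    enzyme + impurity → spent catalyst (k = 8.68 × 10⁵ /M/s)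
    complex A ⇌ enzyme + target (K = 0.0130 M, k = 410 /s)
    starting material + enzyme ⇌ complex A (K = 1500 /M, k = 3.97 × 10⁵ /M/s)

Without the scatter, Thursday's run at the time of its last reading gives 95.1% of target, and the same run with the flask's impurity gives 95.1%. The surviving enzyme is 31.8% of the charge, and the flask holds complex A 20.3%, complex B 0% and enzyme 11.5% beside spent catalyst 68.2%. The neighbour with 0.0066 mol% of enzyme charges 1.58 µM and is overdrawn by 12.0% of its impurity. That neighbour ends with impurity at 12%, spent catalyst at 100% and target at 43.9%.

The numbers in the tables stem from a simulated flask for substances that don't exist, and the scatter is random.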